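**Plan**

Numbering: C1 = C(OH)(CH2OBz), C2 = C=O, C3 = CH2, C4 = CHOH, C5 = CHOBz, C6 = CHOH of the cyclohexanone ring. β is the ring face that carries CH2OBz, so C4-OH and C5-OBz are β and C1-OH and C6-OH are α.
Retrosynthesis: C2=O comes from a temporary C2-OBn carbinol and C6-OH from a C6 ketone. The carbocycle is then cut at C4–C5 (aldol retron) to a pyranoside enol benzoate, and the C1–CH2OBz branch is cut back through a spiro-epoxide to a 4-ulose made from D-glucal.
Enabling feature: at the C6-ketone level the run C6(O)–C5(OBz)–C4(OH)–C3H2 of the six-membered ring is a 2-acyloxy-3-hydroxy ketone. Its ketone can enolise only toward C5 because C1 is quaternary, its aldehyde partner C4 is the anomeric carbon of a 2-deoxy sugar, and the ring oxygen of a methyl 2-deoxy-hex-5-enopyranoside ties C6 to C4 and masks both.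
Forward: the pyran ring of D-glucal holds all six future ring carbons (sugar C-1 to C-6 = C4, C3, C2, C1, C6, C5). The order is O-6/O-3 differentiation, glycoside, 4-ulose, quaternary centre and Z-enol benzoate, after which the pyran ring is exchanged for the carbocycle in one operation; C6 reduction, C2 oxidation and desilylation finish the route.
Stereochemistry: sugar C-3 and C-5 of D-glucal, both erased later, fix C1 by equatorial methylene transfer. The C2-OBn group and the chair transition state fix C4 and C5, and C4-OH then directs hydride to C6.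

Key step: step 10

Assumption: compounds 5 to 12 are drawn as the α-anomers expected from step 3. The anomeric centre is erased in step 10, so any β-anomer can be carried along.

**Step 1**
Reactants: 1 D-glucal
Product: 2 6-O-(tert-butyldiphenylsilyl)-D-glucal
Conditions: TBDPSCl, imidazole, DMF, 0 °C to rt
Reagents that add atoms: tert-butyl(chloro)diphenylsilane, CC(C)(C)[Si](Cl)(c1ccccc1)c1ccccc1
Why: Selective silylation, in which the bulky silyl chloride should react only at the unhindered primary 6-OH.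

**Step 2**
Reactants: 2 6-O-(tert-butyldiphenylsilyl)-D-glucal
Product: 4 3-O-benzyl-6-O-(tert-butyldiphenylsilyl)-D-glucal, via stannylene acetal 3 (not isolated)
Conditions: Bu2SnO, toluene, reflux (Dean–Stark); then BnBr, Bu4NI, 80 °C
Reagents that add atoms: benzyl bromide, BrCc1ccccc1; Bu2SnO, CCCC[Sn](=O)CCCC (tin stays only in 3)
Why: Stannylene-acetal-mediated regioselective O-alkylation, in which the allylic O-3 is the more nucleophilic oxygen of the 3,4-O-stannylene acetal, so it is benzylated and 4-OH stays free.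

**Step 3**
Reactants: 4 3-O-benzyl-6-O-(tert-butyldiphenylsilyl)-D-glucal
Product: 5 methyl 3-O-benzyl-6-O-(tert-butyldiphenylsilyl)-2-deoxy-α-D-arabino-hexopyranoside
Conditions: MeOH, Ph3P·HBr (cat.), CH2Cl2, rt
Reagents that add atoms: methanol, CO
Why: Acid-catalysed addition of an alcohol to a glycal, in which protonation at C-2 gives the oxocarbenium ion, methanol captures it axially (anomeric effect) to set the later erased α centre, and the O-3 ether is too poor a leaving group for allylic rearrangement.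

**Step 4**
Reactants: 5 methyl 3-O-benzyl-6-O-(tert-butyldiphenylsilyl)-2-deoxy-α-D-arabino-hexopyranoside
Product: 6 methyl 3-O-benzyl-6-O-(tert-butyldiphenylsilyl)-2-deoxy-α-D-threo-hexopyranosid-4-ulose
Conditions: Dess–Martin periodinane, CH2Cl2, rt
Reagents that add atoms: none
Why: Dess–Martin oxidation of the only free hydroxyl under non-basic conditions, which avoids β-elimination of the 6-silyloxy group.

**Step 5**
Reactants: 6 methyl 3-O-benzyl-6-O-(tert-butyldiphenylsilyl)-2-deoxy-α-D-threo-hexopyranosid-4-ulose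
Product: 7 methyl 4,4'-anhydro-3-O-benzyl-6-O-(tert-butyldiphenylsilyl)-2-deoxy-4-C-(hydroxymethyl)-α-D-lyxo-hexopyranoside (spiro-epoxide)
Conditions: Me3S(O)I, NaH, DMSO–THF, rt
Reagents that add atoms: trimethylsulfoxonium iodide, C[S+](C)(C)=O.[I-]
Why: Corey–Chaykovsky epoxidation, in which the stabilised sulfoxonium ylide adds reversibly and the betaine with the new C–C bond equatorial closes, so CH2 ends equatorial and the epoxide oxygen axial in the chair anchored by the equatorial groups at sugar C-3 and C-5, which sets target C1.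

**Step 6**
Reactants: 7 spiro-epoxide
Product: 8 methyl 4-C-(benzoyloxymethyl)-3-O-benzyl-6-O-(tert-butyldiphenylsilyl)-2-deoxy-α-D-lyxo-hexopyranoside
Conditions: PhCO2H, PhCO2Cs (0.2 equiv), DMF, 80 °C
Reagents that add atoms: benzoic acid, O=C(O)c1ccccc1
Why: SN2 opening of a 2,2-disubstituted epoxide by carboxylate at the unsubstituted CH2 terminus, which installs the primary benzoate directly and leaves the C–O bond at the quaternary centre untouched.

**Step 7**
Reactants: 8 methyl 4-C-(benzoyloxymethyl)-3-O-benzyl-6-O-(tert-butyldiphenylsilyl)-2-deoxy-α-D-lyxo-hexopyranoside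
Product: 9 methyl 4-C-(benzoyloxymethyl)-3-O-benzyl-2-deoxy-α-D-lyxo-hexopyranoside
Conditions: Bu4NF, AcOH, THF, rt
Reagents that add atoms: none
Why: Fluoride-mediated desilylation, buffered with acetic acid so that no free alkoxide can shift the benzoate and the acid-labile 2-deoxyglycoside is spared.

**Step 8**
Reactants: 9 methyl 4-C-(benzoyloxymethyl)-3-O-benzyl-2-deoxy-α-D-lyxo-hexopyranoside
Product: 10 methyl 4-C-(benzoyloxymethyl)-3-O-benzyl-2-deoxy-4,6-bis-O-(triethylsilyl)-α-D-lyxo-hexopyranoside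
Conditions: TESOTf, 2,6-lutidine, CH2Cl2, 0 °C to rt
Reagents that add atoms: triethylsilyl triflate, CC[Si](CC)(CC)OS(=O)(=O)C(F)(F)F
Why: Silyl triflate silylation, reactive enough for the hindered tertiary hydroxyl, which must be blocked so that it cannot later trap the aldehyde of step 10 as a furanose lactol.

**Step 9**
Reactants: 10 methyl 4-C-(benzoyloxymethyl)-3-O-benzyl-2-deoxy-4,6-bis-O-(triethylsilyl)-α-D-lyxo-hexopyranoside
Product: 12 methyl (Z)-6-O-benzoyl-4-C-(benzoyloxymethyl)-3-O-benzyl-2-deoxy-4-O-triethylsilyl-hex-5-enopyranoside, via 6-aldehyde 11 (not isolated)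
Conditions: (COCl)2, DMSO, CH2Cl2, −78 to −40 °C; Et3N, to 0 °C; then Bz2O, DMAP, rt to 40 °C
Reagents that add atoms: benzoic anhydride, O=C(OC(=O)c1ccccc1)c1ccccc1
Why: Swern oxidation turns a primary triethylsilyl ether directly into the aldehyde while the tertiary one is inert, and amine-promoted enolisation with DMAP-catalysed O-benzoylation (enol ester formation) should give the Z isomer because the benzoyloxy group turns away from the fully substituted sugar C-4.

**Step 10**
Reactants: 12 methyl (Z)-6-O-benzoyl-4-C-(benzoyloxymethyl)-3-O-benzyl-2-deoxy-4-O-triethylsilyl-hex-5-enopyranoside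
Product: 14 [3-(benzoyloxy)-6-(benzyloxy)-4-hydroxy-2-oxo-1-(triethylsilyloxy)cyclohexyl]methyl benzoate, via mercurio keto aldehyde 13 (not isolated)
Conditions: Hg(OCOCF3)2 (0.1 equiv), acetone–H2O (4:1), rt
Reagents that add atoms: water, O; Hg(OCOCF3)2, O=C(O[Hg]OC(=O)C(F)(F)F)C(F)(F)F (mercury stays only in 13)
Why: Ferrier carbocyclization: Hg(OCOCF3)2 (divalent mercury) adds to the doubly oxygenated C6=C5 double bond (sugar C-5=C-6) with water entering at C6, the hemiketal collapses to the C6 ketone while the former ring oxygen stays on C4 and methanol leaves, and the mercury enolate of the open-chain α-mercurio keto aldehyde 13 attacks the C4 aldehyde through C5, after which protonolysis of the mercury alkoxide returns the catalyst. The closest known reaction type is this same carbocyclization run on 6-O-acyl-hex-5-enopyranosides, which gives 2-acyloxy-3-hydroxycyclohexanones. The carbocycle closes in the 6-(enolendo)-exo-trig mode through a chair that inherits the pyranoside pattern (C2-OBn and C1-CH2OBz equatorial, C1-OTES axial). At C4 the aldehyde oxygen takes the axial site, within reach of the mercury on the enolate oxygen, so the new hydroxyl should come out trans to the equatorial C2-OBn (β face), and at C5 the benzoyloxy group takes the equatorial site (β, cis to C4-OH), a placement that the epimerisable α-keto position also favours thermodynamically. The step needs a single enolisation site (secured because C1 is quaternary), attack of mercury on the only alkene present, and freedom from β-elimination, retro-aldol cleavage and acyl shift (secured by the neutral to weakly acidic aqueous acetone and by the silyl group on C1-O, which prevents a furanose lactol). The benzoate on C5-O and the free hydroxyl on C4 arise already differentiated, and both anomers of 12 funnel into the same 13.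

**Step 11**
Reactants: 14 [3-(benzoyloxy)-6-(benzyloxy)-4-hydroxy-2-oxo-1-(triethylsilyloxy)cyclohexyl]methyl benzoate
Product: 15 [3-(benzoyloxy)-6-(benzyloxy)-2,4-dihydroxy-1-(triethylsilyloxy)cyclohexyl]methyl benzoate
Conditions: Me4NBH(OAc)3, MeCN–AcOH (1:1), −20 °C
Reagents that add atoms: none
Why: Evans–Saksena hydroxyl-directed reduction, in which the axial C4-OH binds boron and delivers hydride to C6 from its own (β) face, so the new C6-OH should be equatorial, α, 1,3-anti to C4-OH and trans to C5-OBz.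

**Step 12**
Reactants: 15 [3-(benzoyloxy)-6-(benzyloxy)-2,4-dihydroxy-1-(triethylsilyloxy)cyclohexyl]methyl benzoate
Product: 16 [3-(benzoyloxy)-6-(benzyloxy)-1,2,4-tris(triethylsilyloxy)cyclohexyl]methyl benzoate
Conditions: TESOTf, 2,6-lutidine, CH2Cl2, −78 to 0 °C
Reagents that add atoms: triethylsilyl triflate, CC[Si](CC)(CC)OS(=O)(=O)C(F)(F)F
Why: Silyl triflate silylation with a non-nucleophilic base covers both secondary hydroxyls, including the hindered C6-OH, without generating an alkoxide that could move the C5 benzoate.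

**Step 13**
Reactants: 16 [3-(benzoyloxy)-6-(benzyloxy)-1,2,4-tris(triethylsilyloxy)cyclohexyl]methyl benzoate
Product: 17 [3-(benzoyloxy)-6-hydroxy-1,2,4-tris(triethylsilyloxy)cyclohexyl]methyl benzoate
Conditions: H2 (1 atm), Pd(OH)2/C, EtOAc, rt
Reagents that add atoms: none
Why: Catalytic hydrogenolysis of the benzyl ether, to which benzoates and, in ethyl acetate, triethylsilyl ethers are inert.

**Step 14**
Reactants: 17 [3-(benzoyloxy)-6-hydroxy-1,2,4-tris(triethylsilyloxy)cyclohexyl]methyl benzoate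
Product: 18 [3-(benzoyloxy)-6-oxo-1,2,4-tris(triethylsilyloxy)cyclohexyl]methyl benzoate
Conditions: Dess–Martin periodinane, CH2Cl2, 0 °C to rt
Reagents that add atoms: none
Why: Dess–Martin oxidation of the only free hydroxyl erases the temporary C2 stereocentre and gives the ketone under neutral conditions that should not expel the β-silyloxy group at C4.

**Step 15**
Reactants: 18 [3-(benzoyloxy)-6-oxo-1,2,4-tris(triethylsilyloxy)cyclohexyl]methyl benzoate
Product: 19 [(1S,2S,3R,4R)-3-(benzoyloxy)-1,2,4-trihydroxy-6-oxocyclohexyl]methyl benzoate (target)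
Conditions: HF·pyridine, pyridine, THF, 0 °C to rt
Reagents that add atoms: none
Why: Fluoride-mediated cleavage of the three triethylsilyl ethers in a weakly acidic buffered medium, which should spare the β-hydroxy ketone from elimination and retro-aldol cleavage and keep both benzoates in place.

**Compound list**

1 | D-glucal (1,5-anhydro-2-deoxy-D-arabino-hex-1-enitol) | C1=C[C@@H](O)[C@H](O)[C@@H](CO)O1 | starting material
2 | 6-O-(tert-butyldiphenylsilyl)-D-glucal | C1=C[C@@H](O)[C@H](O)[C@@H](CO[Si](c2ccccc2)(c2ccccc2)C(C)(C)C)O1 | intermediate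
3 | 3,4-O-dibutylstannylene acetal of 2 | C1=C[C@H]2O[Sn](CCCC)(CCCC)O[C@@H]2[C@@H](CO[Si](c3ccccc3)(c3ccccc3)C(C)(C)C)O1 | intermediate
4 | 3-O-benzyl-6-O-(tert-butyldiphenylsilyl)-D-glucal | C1=C[C@@H](OCc2ccccc2)[C@H](O)[C@@H](CO[Si](c2ccccc2)(c2ccccc2)C(C)(C)C)O1 | intermediate
5 | methyl 3-O-benzyl-6-O-(tert-butyldiphenylsilyl)-2-deoxy-α-D-arabino-hexopyranoside | CO[C@@H]1C[C@@H](OCc2ccccc2)[C@H](O)[C@@H](CO[Si](c2ccccc2)(c2ccccc2)C(C)(C)C)O1 | intermediate
6 | methyl 3-O-benzyl-6-O-(tert-butyldiphenylsilyl)-2-deoxy-α-D-threo-hexopyranosid-4-ulose | CO[C@@H]1C[C@@H](OCc2ccccc2)C(=O)[C@@H](CO[Si](c2ccccc2)(c2ccccc2)C(C)(C)C)O1 | intermediate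
7 | methyl 4,4'-anhydro-3-O-benzyl-6-O-(tert-butyldiphenylsilyl)-2-deoxy-4-C-(hydroxymethyl)-α-D-lyxo-hexopyranoside (spiro-epoxide; O axial, CH2 equatorial) | CO[C@@H]1C[C@@H](OCc2ccccc2)[C@]2(CO2)[C@@H](CO[Si](c2ccccc2)(c2ccccc2)C(C)(C)C)O1 | intermediate
8 | methyl 4-C-(benzoyloxymethyl)-3-O-benzyl-6-O-(tert-butyldiphenylsilyl)-2-deoxy-α-D-lyxo-hexopyranoside (axial tertiary 4-OH) | CO[C@@H]1C[C@@H](OCc2ccccc2)[C@](O)(COC(=O)c2ccccc2)[C@@H](CO[Si](c2ccccc2)(c2ccccc2)C(C)(C)C)O1 | intermediate
9 | methyl 4-C-(benzoyloxymethyl)-3-O-benzyl-2-deoxy-α-D-lyxo-hexopyranoside (4,6-diol) | CO[C@@H]1C[C@@H](OCc2ccccc2)[C@](O)(COC(=O)c2ccccc2)[C@@H](CO)O1 | intermediate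
10 | methyl 4-C-(benzoyloxymethyl)-3-O-benzyl-2-deoxy-4,6-bis-O-(triethylsilyl)-α-D-lyxo-hexopyranoside | CO[C@@H]1C[C@@H](OCc2ccccc2)[C@](O[Si](CC)(CC)CC)(COC(=O)c2ccccc2)[C@@H](CO[Si](CC)(CC)CC)O1 | intermediate
11 | methyl 4-C-(benzoyloxymethyl)-3-O-benzyl-2-deoxy-4-O-triethylsilyl-α-D-lyxo-hexodialdo-1,5-pyranoside (6-aldehyde) | CO[C@@H]1C[C@@H](OCc2ccccc2)[C@](O[Si](CC)(CC)CC)(COC(=O)c2ccccc2)[C@@H](C=O)O1 | intermediate
12 | methyl (Z)-6-O-benzoyl-4-C-(benzoyloxymethyl)-3-O-benzyl-2-deoxy-4-O-triethylsilyl-hex-5-enopyranoside (C-1, C-3 and C-4 configured as in 10; OBz cis to the ring oxygen) | CO[C@@H]1C[C@@H](OCc2ccccc2)[C@](O[Si](CC)(CC)CC)(COC(=O)c2ccccc2)/C(=C/OC(=O)c2ccccc2)O1 | intermediate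
13 | open-chain keto aldehyde: C4 aldehyde, C6 ketone, C5 bearing OBz and HgOCOCF3 (C5 configuration undefined) | O=CC[C@@H](OCc1ccccc1)[C@](O[Si](CC)(CC)CC)(COC(=O)c1ccccc1)C(=O)C([Hg]OC(=O)C(F)(F)F)OC(=O)c1ccccc1 | intermediate
14 | [3-(benzoyloxy)-6-(benzyloxy)-4-hydroxy-2-oxo-1-(triethylsilyloxy)cyclohexyl]methyl benzoate (C6 ketone; C1 α-OTES; C2 α-OBn; C4 β-OH; C5 β-OBz) | O[C@@H]1C[C@@H](OCc2ccccc2)[C@](O[Si](CC)(CC)CC)(COC(=O)c2ccccc2)C(=O)[C@@H]1OC(=O)c2ccccc2 | intermediate
15 | [3-(benzoyloxy)-6-(benzyloxy)-2,4-dihydroxy-1-(triethylsilyloxy)cyclohexyl]methyl benzoate (as 14, with C6 α-OH) | O[C@@H]1C[C@@H](OCc2ccccc2)[C@](O[Si](CC)(CC)CC)(COC(=O)c2ccccc2)[C@@H](O)[C@@H]1OC(=O)c2ccccc2 | intermediate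
16 | [3-(benzoyloxy)-6-(benzyloxy)-1,2,4-tris(triethylsilyloxy)cyclohexyl]methyl benzoate (C1 α, C6 α, C4 β OTES; C2 α-OBn; C5 β-OBz) | CC[Si](CC)(CC)O[C@@H]1C[C@@H](OCc2ccccc2)[C@](O[Si](CC)(CC)CC)(COC(=O)c2ccccc2)[C@@H](O[Si](CC)(CC)CC)[C@@H]1OC(=O)c2ccccc2 | intermediate
17 | [3-(benzoyloxy)-6-hydroxy-1,2,4-tris(triethylsilyloxy)cyclohexyl]methyl benzoate (as 16, with C2 α-OH) | CC[Si](CC)(CC)O[C@@H]1C[C@@H](O)[C@](O[Si](CC)(CC)CC)(COC(=O)c2ccccc2)[C@@H](O[Si](CC)(CC)CC)[C@@H]1OC(=O)c2ccccc2 | intermediate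
18 | [3-(benzoyloxy)-6-oxo-1,2,4-tris(triethylsilyloxy)cyclohexyl]methyl benzoate (as 16, with C2 ketone) | CC[Si](CC)(CC)O[C@@H]1CC(=O)[C@](O[Si](CC)(CC)CC)(COC(=O)c2ccccc2)[C@@H](O[Si](CC)(CC)CC)[C@@H]1OC(=O)c2ccccc2 | intermediate
19 | [(1S,2S,3R,4R)-3-(benzoyloxy)-1,2,4-trihydroxy-6-oxocyclohexyl]methyl benzoate | O=C(OC[C@@]1(O)C(=O)C[C@@H](O)[C@@H](OC(=O)c2ccccc2)[C@@H]1O)c1ccccc1 | target

Total step count: 15. Longest linear sequence: 15.

**Steps most likely to fail**

Step 10. The mercury enolate may be protonated before it closes the ring. The closure may also run with poor facial control at C4 or C5, or the β-hydroxy ketone may eliminate.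
- The fallback sets out from 12 and separates unmasking from ring closure.
- Mild hydrolysis (AcOH–H2O–THF, rt) of the very labile 2-deoxyglycoside, followed by tautomerisation of the released enol, should give the isolable open-chain keto aldehyde F1.
- A base-catalysed intramolecular aldol addition (DBU cat., toluene, low temperature), the reaction type known for aldohexos-5-uloses, then closes the same bond under equilibrating control and comes back to the route at 14.

Step 9. The aldehyde enolate may expel the axial 4-silyloxy group (E1cB) faster than it is benzoylated, or the enol ester may form with poor geometric control. The fallback sets out from 9 and brings in the C5 oxygen after the ring closure instead of before it.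
- Appel-type iodination (I2, PPh3, imidazole) should give the 6-iodide F2.
- TESOTf and 2,6-lutidine give its 4-O-triethylsilyl ether F3.
- DBU-induced dehydroiodination gives the unsubstituted hex-5-enopyranoside F4.
- The same Hg(OCOCF3)2-catalysed carbocyclization gives the C5-unsubstituted β-hydroxy ketone F5.
- Because C1 is quaternary, F5 can form an enamine only toward C5. α-Benzoyloxylation with N-methyl-O-benzoylhydroxylamine hydrochloride (DMSO, rt, [3,3] shift of the N-acyloxy enamine) should therefore place the benzoate there, equatorial after equilibration, and the route is rejoined at 14.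

Step 5. Methylene transfer may show poor facial selectivity, or the basic ylide may trigger β-elimination of the 6-silyloxy group. The fallback sets out from 6 and uses a bulky, weakly basic hydroxymethyl anion equivalent.
- iPrOMe2SiCH2MgCl (THF, 0 °C) should attack equatorially to give the axial tertiary alcohol F6.
- Tamao–Fleming oxidation (H2O2, KF, KHCO3, THF–MeOH) gives the 4-C-hydroxymethyl diol F7.
- Selective benzoylation of the primary hydroxyl (BzCl, pyridine, −20 °C) comes back to the route at 8.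

**Further compounds**

F1 | step 10 | open-chain keto aldehyde: C4 aldehyde, C6 ketone, C5 as CH2OBz, C2 OBn and C1 OTES/CH2OBz as in 12 | O=CC[C@@H](OCc1ccccc1)[C@](O[Si](CC)(CC)CC)(COC(=O)c1ccccc1)C(=O)COC(=O)c1ccccc1
F2 | step 9 | methyl 4-C-(benzoyloxymethyl)-3-O-benzyl-2,6-dideoxy-6-iodo-α-D-lyxo-hexopyranoside | CO[C@@H]1C[C@@H](OCc2ccccc2)[C@](O)(COC(=O)c2ccccc2)[C@@H](CI)O1
F3 | step 9 | 4-O-triethylsilyl ether of F2 | CO[C@@H]1C[C@@H](OCc2ccccc2)[C@](O[Si](CC)(CC)CC)(COC(=O)c2ccccc2)[C@@H](CI)O1
F4 | step 9 | methyl 4-C-(benzoyloxymethyl)-3-O-benzyl-2,6-dideoxy-4-O-triethylsilyl-hex-5-enopyranoside (C-1, C-3, C-4 as in F3) | CO[C@@H]1C[C@@H](OCc2ccccc2)[C@](O[Si](CC)(CC)CC)(COC(=O)c2ccccc2)C(=C)O1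
F5 | step 9 | [6-(benzyloxy)-4-hydroxy-2-oxo-1-(triethylsilyloxy)cyclohexyl]methyl benzoate (as 14 without the C5 benzoate) | O[C@@H]1C[C@@H](OCc2ccccc2)[C@](O[Si](CC)(CC)CC)(COC(=O)c2ccccc2)C(=O)C1
F6 | step 5 | methyl 3-O-benzyl-6-O-(tert-butyldiphenylsilyl)-2-deoxy-4-C-[(isopropoxydimethylsilyl)methyl]-α-D-lyxo-hexopyranoside | CO[C@@H]1C[C@@H](OCc2ccccc2)[C@](O)(C[Si](C)(C)OC(C)C)[C@@H](CO[Si](c2ccccc2)(c2ccccc2)C(C)(C)C)O1
F7 | step 5 | methyl 3-O-benzyl-6-O-(tert-butyldiphenylsilyl)-2-deoxy-4-C-(hydroxymethyl)-α-D-lyxo-hexopyranoside | CO[C@@H]1C[C@@H](OCc2ccccc2)[C@](O)(CO)[C@@H](CO[Si](c2ccccc2)(c2ccccc2)C(C)(C)C)O1
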